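**Plan**
The target is 8-(3,4-dimethoxyphenyl)-2,6-dimethoxy-1,4-naphthoquinone, an achiral molecule.
Retrosynthesis: the quinone is taken back to its naphthalene-1,4-diol, then the C4–C4a bond of ring B is cut, which returns a 4-aryl-4-hydroxy-3-methoxycyclobutenone. Next the C1–C8a aryl–carbinol bond is cut (aryllithium plus methyl semisquarate), and last the C8–C1' biaryl bond (Suzuki coupling).
Enabling feature: ring B carbons C1(O), C2(OMe), C3(H) and C4(O) are the four carbons of a 4-hydroxy-3-methoxycyclobutenone bound through its carbinol carbon to C8a. The veratryl group on C8 leaves C4a as the only free ortho carbon of ring A.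
Forward order: the biaryl bond is made first, the four-membered ring is then attached, ring B arises by ring opening and 6π closure, and the diol is oxidised.
Stereochemistry: the target has none; the racemic centres met on the way are erased.

Key step: step 4

Assumption: the racemic intermediates (the reduced squarate, the aryl carbinol and the transient bicyclic dienone) are each drawn as one arbitrary enantiomer, and the three starting materials are taken as commercial.

**Route**

Step 1
Reactants: 1 dimethyl squarate (3,4-dimethoxycyclobut-3-ene-1,2-dione)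
Product: 3 3-methoxycyclobut-3-ene-1,2-dione (methyl semisquarate), via 4-hydroxy-2,3-dimethoxycyclobut-2-en-1-one 2 (not isolated)
Conditions: LiAlH(OtBu)3 (1.05 equiv), THF, −78 to −20 °C; 1 M HCl quench; crude 2, conc. HCl (cat.), CH2Cl2, rt
Reagents that add atoms: water, O (source of the new C2 carbonyl oxygen; an equal amount of water leaves from the carbinol)
Why: The bulky hydride LiAlH(OtBu)3 should add once, 1,2, to one of the two equivalent vinylogous-ester carbonyls, and acid then ionises the allylic carbinol, water captures the methoxy-stabilised cation and methanol is lost, which is the standard reduction–hydrolysis route from dialkyl squarates to semisquarate esters; the racemic carbinol centre of 2 disappears in this step.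

Step 2
Reactants: 4 4-bromo-3-iodoanisole (1-bromo-2-iodo-4-methoxybenzene); 5 3,4-dimethoxyphenylboronic acid
Product: 6 2-bromo-3',4',5-trimethoxy-1,1'-biphenyl
Conditions: Pd(PPh3)4 (3 mol %), 5 (1.05 equiv), 2 M aq. Na2CO3, DME, 80 °C
Reagents that add atoms: none
Why: Suzuki–Miyaura coupling in which zerovalent palladium inserts into the C–I bond far faster than into the C–Br bond, the latter being further deactivated by the para methoxy donor, so that with a near-stoichiometric amount of boronic acid only the iodide position should be arylated.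

Step 3
Reactants: 6 2-bromo-3',4',5-trimethoxy-1,1'-biphenyl; 3 3-methoxycyclobut-3-ene-1,2-dione
Product: 8 4-[2-(3,4-dimethoxyphenyl)-4-methoxyphenyl]-4-hydroxy-3-methoxycyclobut-2-en-1-one (racemic), via [2-(3,4-dimethoxyphenyl)-4-methoxyphenyl]lithium 7 (not isolated)
Conditions: n-BuLi (1.0 equiv), THF, −78 °C; cannulate into 3 (1.2 equiv), THF, −78 °C; sat. aq. NH4Cl
Reagents that add atoms: none
Why: Bromine–lithium exchange is much faster than ortho-lithiation at −78 °C, and the aryllithium should add 1,2 to the C2 carbonyl of 3, which is ketone-like and more electrophilic than the C1 carbonyl deactivated as a vinylogous ester (the established regiochemistry for organolithium additions to 3-alkoxycyclobutenediones), while inverse addition keeps the base from meeting an excess of itself; the new carbinol stereocentre forms as a racemate, which is of no consequence because step 4 erases it.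

Step 4
Reactants: 8 4-[2-(3,4-dimethoxyphenyl)-4-methoxyphenyl]-4-hydroxy-3-methoxycyclobut-2-en-1-one
Product: 11 8-(3,4-dimethoxyphenyl)-2,6-dimethoxynaphthalene-1,4-diol, via (Z)-dienylketene 9 (not isolated), via 4aH-naphthalen-4-one 10 (not isolated)
Conditions: degassed p-xylene (0.02 M), reflux (138 °C), Ar; solvent removed under Ar and the residue taken on at once
Reagents that add atoms: none
Why: Heating should open the cyclobutenone by conrotatory 4π electrocyclic cleavage of the C1–C4 bond, in which the donor hydroxyl rotates outward (torquoselectivity), so that the aryl group lies cis to the ketene in (Z)-dienylketene 9. The ketene carbon then bonds to the free ortho carbon of ring A in a thermal disrotatory 6π electrocyclisation of the ketene–enol–arene triene, which closes ring B as dienone 10; transfer of the 4a hydrogen to oxygen restores aromaticity and gives diol 11. The closest known reaction type is the Moore rearrangement of 4-aryl-4-hydroxycyclobutenones to naphthalene-1,4-diols. No stereocentre is created, and the carbinol centre of 8 and the 4a centre of 10 are both erased. The step needs site selectivity on ring A and the methoxy group next to the peri-substituted carbinol carbon: the veratryl group occupies the other ortho position, so only C4a can accept the ketene carbon, and the methoxy position was fixed by the carbonyl selectivity of step 3. Outward rotation of the hydroxyl also keeps it away from the ketene, which should suppress lactonisation to a furanone, and dilution under argon protects the ketene and the electron-rich diol.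

Step 5
Reactants: 11 8-(3,4-dimethoxyphenyl)-2,6-dimethoxynaphthalene-1,4-diol
Product: 12 8-(3,4-dimethoxyphenyl)-2,6-dimethoxynaphthalene-1,4-dione (target)
Conditions: Ag2O (1.5 equiv), Na2SO4, Et2O/CH2Cl2, rt
Reagents that add atoms: none
Why: Classical two-electron dehydrogenation of a para-hydroquinone to the quinone by Ag2O under neutral, anhydrous conditions, which should leave the aryl methyl ethers and the electron-rich veratryl ring untouched.

**Compound list**
1 | dimethyl squarate (3,4-dimethoxycyclobut-3-ene-1,2-dione) | COC1=C(OC)C(=O)C1=O | starting material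
2 | 4-hydroxy-2,3-dimethoxycyclobut-2-en-1-one (racemic, one enantiomer drawn; not isolated) | COC1=C(OC)[C@@H](O)C1=O | intermediate
3 | 3-methoxycyclobut-3-ene-1,2-dione | COC1=CC(=O)C1=O | intermediate
4 | 4-bromo-3-iodoanisole | COc1ccc(Br)c(I)c1 | starting material
5 | 3,4-dimethoxyphenylboronic acid | COc1ccc(B(O)O)cc1OC | starting material
6 | 2-bromo-3',4',5-trimethoxy-1,1'-biphenyl | COc1ccc(Br)c(-c2ccc(OC)c(OC)c2)c1 | intermediate
7 | [2-(3,4-dimethoxyphenyl)-4-methoxyphenyl]lithium (not isolated) | [Li]c1ccc(OC)cc1-c1ccc(OC)c(OC)c1 | intermediate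
8 | 4-[2-(3,4-dimethoxyphenyl)-4-methoxyphenyl]-4-hydroxy-3-methoxycyclobut-2-en-1-one (racemic, one enantiomer drawn) | COC1=CC(=O)[C@]1(O)c1ccc(OC)cc1-c1ccc(OC)c(OC)c1 | intermediate
9 | (3Z)-4-[2-(3,4-dimethoxyphenyl)-4-methoxyphenyl]-4-hydroxy-3-methoxybuta-1,3-dien-1-one (dienylketene, not isolated) | O=C=C/C(OC)=C(/O)c1ccc(OC)cc1-c1ccc(OC)c(OC)c1 | intermediate
10 | 8-(3,4-dimethoxyphenyl)-1-hydroxy-2,6-dimethoxy-4aH-naphthalen-4-one (racemic, one enantiomer drawn; not isolated) | COC1=CC(=O)[C@@H]2C=C(OC)C=C(-c3ccc(OC)c(OC)c3)C2=C1O | intermediate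
11 | 8-(3,4-dimethoxyphenyl)-2,6-dimethoxynaphthalene-1,4-diol | COc1cc(O)c2cc(OC)cc(-c3ccc(OC)c(OC)c3)c2c1O | intermediate
12 | 8-(3,4-dimethoxyphenyl)-2,6-dimethoxynaphthalene-1,4-dione | COC1=CC(=O)c2cc(OC)cc(-c3ccc(OC)c(OC)c3)c2C1=O | target

**Step count**
Total: 5 steps. Longest linear sequence: 4 steps (4 → 6 → 8 → 11 → 12, or equally 1 → 3 → 8 → 11 → 12).

**Steps most likely to fail, with fallbacks**

Step 3. The hindered, strongly basic biaryllithium may abstract the ring C–H proton of 3, attack C3 in an addition–elimination, or add a second time, instead of adding once to the C2 carbonyl. The fallback attaches the four-membered ring with a smaller, less basic aryl Grignard reagent and moves the biaryl coupling to the end. It sets out from 3 and comes back to the route at 12. Commercial 3-bromo-4-iodoanisole (COc1ccc(I)c(Br)c1) would undergo iodine–magnesium exchange with iPrMgCl·LiCl in THF at −40 °C to give (2-bromo-4-methoxyphenyl)magnesium chloride F1. Addition of F1 to 3 at −78 °C should give 4-(2-bromo-4-methoxyphenyl)-4-hydroxy-3-methoxycyclobut-2-en-1-one F2. Thermolysis in p-xylene as in step 4, with bromine blocking one ortho carbon, should give 8-bromo-2,6-dimethoxynaphthalene-1,4-diol F3. Ag2O would oxidise it to 8-bromo-2,6-dimethoxynaphthalene-1,4-dione F4. A Suzuki coupling of F4 with 5 (Pd(dppf)Cl2, K3PO4, dioxane, 80 °C) would then deliver 12.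

Step 1. The single-hydride reduction may run on to over-reduced material, and the small, very electrophilic methyl semisquarate may hydrolyse or oligomerise during the acid step and isolation. The fallback carries the better-documented isopropyl ester through the sequence and exchanges the alkoxy group at the end. It sets out from 6 and comes back at 12. Commercial diisopropyl squarate would be reduced with LiAlH(OtBu)3 to 4-hydroxy-2,3-di(propan-2-yloxy)cyclobut-2-en-1-one F5 and hydrolysed with HCl to 3-(propan-2-yloxy)cyclobut-3-ene-1,2-dione F6. Aryllithium 7, made from 6 as in step 3, should add to F6 to give 4-[2-(3,4-dimethoxyphenyl)-4-methoxyphenyl]-4-hydroxy-3-(propan-2-yloxy)cyclobut-2-en-1-one F7. Thermolysis would give 8-(3,4-dimethoxyphenyl)-6-methoxy-2-(propan-2-yloxy)naphthalene-1,4-diol F8, and Ag2O would give 8-(3,4-dimethoxyphenyl)-6-methoxy-2-(propan-2-yloxy)naphthalene-1,4-dione F9. Acid-catalysed alkoxy exchange of this vinylogous ester in methanol (cat. H2SO4, MeOH, reflux) should then give 12.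

Step 4. The free hydroxyl may trap the ketene (inward rotation followed by lactonisation to a furanone), or the electron-rich diol may decompose at the temperature of the thermolysis. The fallback masks the hydroxyl before ring opening. It sets out from 8 and comes back at 11. Silylation of 8 (Me3SiOTf, 2,6-lutidine, CH2Cl2, −78 °C) would give 4-[2-(3,4-dimethoxyphenyl)-4-methoxyphenyl]-3-methoxy-4-(trimethylsilyloxy)cyclobut-2-en-1-one F10. Its thermolysis in p-xylene should follow the same ring opening and 6π closure to 5-(3,4-dimethoxyphenyl)-3,7-dimethoxy-4-(trimethylsilyloxy)naphthalen-1-ol F11. Mild desilylation (1 M HCl, THF, rt) would release 11.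

**Further compounds**
F1 | step 3 | (2-bromo-4-methoxyphenyl)magnesium chloride | COc1ccc([Mg]Cl)c(Br)c1
F2 | step 3 | 4-(2-bromo-4-methoxyphenyl)-4-hydroxy-3-methoxycyclobut-2-en-1-one (racemic, one enantiomer drawn) | COC1=CC(=O)[C@]1(O)c1ccc(OC)cc1Br
F3 | step 3 | 8-bromo-2,6-dimethoxynaphthalene-1,4-diol | COc1cc(O)c2cc(OC)cc(Br)c2c1O
F4 | step 3 | 8-bromo-2,6-dimethoxynaphthalene-1,4-dione | COC1=CC(=O)c2cc(OC)cc(Br)c2C1=O
F5 | step 1 | 4-hydroxy-2,3-di(propan-2-yloxy)cyclobut-2-en-1-one (racemic, one enantiomer drawn) | CC(C)OC1=C(OC(C)C)[C@@H](O)C1=O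
F6 | step 1 | 3-(propan-2-yloxy)cyclobut-3-ene-1,2-dione | CC(C)OC1=CC(=O)C1=O
F7 | step 1 | 4-[2-(3,4-dimethoxyphenyl)-4-methoxyphenyl]-4-hydroxy-3-(propan-2-yloxy)cyclobut-2-en-1-one (racemic, one enantiomer drawn) | CC(C)OC1=CC(=O)[C@]1(O)c1ccc(OC)cc1-c1ccc(OC)c(OC)c1
F8 | step 1 | 8-(3,4-dimethoxyphenyl)-6-methoxy-2-(propan-2-yloxy)naphthalene-1,4-diol | CC(C)Oc1cc(O)c2cc(OC)cc(-c3ccc(OC)c(OC)c3)c2c1O
F9 | step 1 | 8-(3,4-dimethoxyphenyl)-6-methoxy-2-(propan-2-yloxy)naphthalene-1,4-dione | CC(C)OC1=CC(=O)c2cc(OC)cc(-c3ccc(OC)c(OC)c3)c2C1=O
F10 | step 4 | 4-[2-(3,4-dimethoxyphenyl)-4-methoxyphenyl]-3-methoxy-4-(trimethylsilyloxy)cyclobut-2-en-1-one (racemic, one enantiomer drawn) | COC1=CC(=O)[C@]1(O[Si](C)(C)C)c1ccc(OC)cc1-c1ccc(OC)c(OC)c1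
F11 | step 4 | 5-(3,4-dimethoxyphenyl)-3,7-dimethoxy-4-(trimethylsilyloxy)naphthalen-1-ol | COc1cc(O)c2cc(OC)cc(-c3ccc(OC)c(OC)c3)c2c1O[Si](C)(C)C
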